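3 questions stand on blue and teal, and one number serves them.

| flask | substrate | reagent | initiator | radical scavenger | temperature | remark | time |
|---|---|---|---|---|---|---|---|
| autumn | 0.050 M | 1.05 equiv | 7.5 mol% | 0.064 mol% | 20 °C | run made earlier |  |
| blue | 0.050 M | 1.05 equiv | 5 mol% | 0.064 mol% |  | at 20 °C until 80 s, from then on at 40 °C | 4.0 min |
| teal | 0.20 M | 1.05 equiv | 5 mol% | 0.1 mol% |  | at 40 °C throughout | 4.0 min |

autumn run (percent of the substrate charged)

| time / s | target / % |
|---|---|
| 10.0 | 16.1 |
| 15.0 | 23.0 |
| 20.0 | 28.5 |
| 30.0 | 39.7 |
| 40.0 | 48.4 |
| 50.0 | 55.4 |

(scatter of a reading: 0.3 percentage points)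

- the numbers in the tables scatter by 0.3 percentage points (one standard deviation)
- the earlier runs do not show what temperature does; that part of a forecast is a guess
- where the amount of substrate changes, what is given in equivalents or mol% on it follows
- no earlier run changes the charge of initiator; that part of a forecast is a guess
- no earlier run changes the charge of radical scavenger; that part of a forecast is a guess

- which one finishes higher in amount of target, in percent of the substrate charged ("neither" within 2 percentage points) (blue / teal / neither)
- amount of target at the end, in percent of the substrate charged, blue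
- amount of target at the end, in percent of the substrate charged, teal

In the autumn run, with substrate taken as charge minus target, substrate falls in a pseudo-first-order way, but its constant fades: ln(charge over substrate left) per unit time reads 0.01742 s⁻¹ at 15.0 s and 0.01615 s⁻¹ at 50.0 s. Read as an exponential fade, this gives a fade rate of 0.004344 s⁻¹ and a starting constant of 0.0180 s⁻¹. Their ratio, 4.14, is the reach, the whole logarithmic loss of substrate that a charge of initiator can buy before it dies. In a flask held at one temperature, the fraction of substrate left once the initiator has died is then exp(−reach). This is a loose reading, since the two rates differ by 7.29%.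

My reckoning rests on guesses. Reach is taken to go with the square root of the initiator concentration, as for chains ending in pairs, and at 40 °C decay is taken to speed up by a factor 4 and the chain rate by 2, dividing reach by 2.

Blue at 20 °C has a reach of 3.38 and spends 29.4% of it by 80 s. The remainder is divided by 2, giving 2.19 and 88.8%. Teal gets 3.38 and 96.6%, so teal leads by 7.8 percentage points, beyond the margin.

One number is enough if the clock outlasts the initiator. On the guess, the unspent part of the hot reach at the end is 6.20% in blue and 1.54% in teal.

The forecast says neither, with 95% (86% to 99.5%) for blue and 97.5% (90% to 100%) for teal, on the ground that “Both approach completion, so the gap is probably under 2 points”, which differs from the reckoning above.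

Blue ends at 87.5% and teal at 96.5%, so teal finishes higher; ten times the time  changes neither.

    initiator → 2 initiating radical (k = 0.0110 s⁻¹, Ea = 91.0 kJ mol⁻¹)
    substrate + initiating radical → capped initiator + first chain carrier (k = 2.40 × 10⁵ L mol⁻¹ s⁻¹, Ea = 23.0 kJ mol⁻¹)
    reagent + first chain carrier → target + second chain carrier (k = 1.40 × 10⁵ L mol⁻¹ s⁻¹, Ea = 24.0 kJ mol⁻¹)
    substrate + second chain carrier → by-product + first chain carrier (k = 20000 L mol⁻¹ s⁻¹, Ea = 33.0 kJ mol⁻¹)
    2 second chain carrier → ended chains A (k = 6.00 × 10⁷ L mol⁻¹ s⁻¹, Ea = 14.0 kJ mol⁻¹)
    first chain carrier + radical scavenger → ended chains B (k = 8.50 × 10⁶ L mol⁻¹ s⁻¹, Ea = 18.0 kJ mol⁻¹)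
    (constants at 20 °C)

The substrate left, 12% in blue and 3.4% in teal, gives reaches of 2.09 and 3.37. The neighbouring flask is teal kept at 65 °C. Dividing by 2 for each step as wide as 20 °C to 40 °C takes teal's reach to 1.42, which means 75.8% target. That flask gives 85.1%, with initiator at 0% and 15% of substrate left, a reach of 1.91, lower than teal's.

(The runs were computed for an exercise, and the scatter is random.)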